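Retrosynthesis: the ester C–O bond at C5 is cut first (dienoic acid + 5-hydroxy lactone); then C3=C4 and C5–C6 of the dihydropyranone are cut together, which opens the ring to an acyclic allyl vinyl ether carrying a phosphonoacetate on O1; the acid is cut at C2=C3, at C4=C5 and at its C6 methyl group.
Enabling feature: the syn C5–O/C6–O pair of the ring with an (E)-propenyl group (C7=C8–C9) on C6. C5–C6 plus C7=C8 can be written back as the array C5=C4–O–C8–C7=C6, and the ring ester O1–C2–C3 puts C3 six atoms from the C4 carbonyl that this array releases.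
Forward order: (S)-but-3-yn-2-ol is O-alkylated with the C4–C5 unit, its alkyne is turned into the (Z)-enol phosphonoacetate (C6–O1–C2–C3), and the side arm is oxidized to the aldehyde and enolized to the (Z)-silyl enol ether. Heating then joins C5–C6 by a [3,3] shift, and the freed C4 aldehyde closes the only ring by intramolecular olefination; desilylation and esterification with the separately built acid finish the route.
Stereochemistry: C5 and C6 both come from the carbinol centre of (S)-but-3-yn-2-ol by 1,3-chirality transfer through a chair (Z,Z alkenes give the syn pair; the equatorial methyl gives the E-propenyl group and erases the old centre). The side-chain centre comes from an Evans methylation, the E-alkenes of the acid from Wittig and HWE steps, and the ring Z-alkene from ring closure.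

Key step: step 6

Remark: O1 and C2–C6 are the ring atoms of the dihydropyranone and C7–C9 the propenyl carbons counted from C6; these labels are kept for the same atoms in every precursor.

Step 1
Reactants: 1 (S)-but-3-yn-2-ol; 2 (2-bromoethoxy)(tert-butyl)dimethylsilane
Product: 3 (S)-tert-butyl[2-(but-3-yn-2-yloxy)ethoxy]dimethylsilane
Conditions: NaH, Bu4NI (cat.), THF/DMF, 0 °C → rt
Reagents that add atoms: none
Why: Williamson ether synthesis: NaH removes only the hydroxyl proton (the alkyne C–H is far less acidic) and the alkoxide displaces the primary bromide, while the carbinol centre keeps all four bonds and its configuration.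

Step 2
Reactants: 3 (S)-tert-butyl[2-(but-3-yn-2-yloxy)ethoxy]dimethylsilane; 4 2-(diethoxyphosphoryl)acetic acid
Product: 5 (1Z,3S)-3-(2-{[tert-butyl(dimethyl)silyl]oxy}ethoxy)but-1-en-1-yl 2-(diethoxyphosphoryl)acetate
Conditions: [RuCl2(p-cymene)]2 (cat.), P(4-ClC6H4)3, DMAP (cat.), PhMe, 60 °C
Reagents that add atoms: none
Why: Ruthenium-catalysed anti-Markovnikov addition of a carboxylic acid to a terminal alkyne (hydro-oxycarbonylation): the carboxylate attacks the α-carbon of the ruthenium vinylidene and protonolysis should deliver the (Z)-enol ester, with the propargylic centre untouched.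

Step 3
Reactants: 5 (1Z,3S)-3-(2-{[tert-butyl(dimethyl)silyl]oxy}ethoxy)but-1-en-1-yl 2-(diethoxyphosphoryl)acetate
Product: 6 (1Z,3S)-3-(2-hydroxyethoxy)but-1-en-1-yl 2-(diethoxyphosphoryl)acetate
Conditions: HF·pyridine, pyridine, THF, 0 °C → rt
Reagents that add atoms: none
Why: Fluoride-mediated desilylation of a primary silyl ether under buffered, non-basic conditions that should leave the enol ester and the phosphonate alone.

Step 4
Reactants: 6 (1Z,3S)-3-(2-hydroxyethoxy)but-1-en-1-yl 2-(diethoxyphosphoryl)acetate
Product: 7 (1Z,3S)-3-(2-oxoethoxy)but-1-en-1-yl 2-(diethoxyphosphoryl)acetate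
Conditions: Dess–Martin periodinane, CH2Cl2, 0 °C → rt
Reagents that add atoms: none
Why: Dess–Martin oxidation of the primary alcohol to the aldehyde; no base is present, so the aldehyde and the phosphonoacetate of the same molecule should not condense.

Step 5
Reactants: 7 (1Z,3S)-3-(2-oxoethoxy)but-1-en-1-yl 2-(diethoxyphosphoryl)acetate
Product: 8 (1Z,3S)-3-{[(Z)-2-{[tert-butyl(dimethyl)silyl]oxy}ethenyl]oxy}but-1-en-1-yl 2-(diethoxyphosphoryl)acetate
Conditions: TBSOTf, Et3N, CH2Cl2, −78 → 0 °C
Reagents that add atoms: tert-butyldimethylsilyl trifluoromethanesulfonate (TBSOTf), CC(C)(C)[Si](C)(C)OS(=O)(=O)C(F)(F)F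
Why: Soft enolization of an aldehyde to its silyl enol ether (silyl triflate/tertiary amine); the O–CH2 group is the only enolizable position and the cis-1,2-dioxygenated (Z) alkene should be favoured, as it is for 1,2-dialkoxyethenes.

Step 6
Reactants: 8 (1Z,3S)-3-{[(Z)-2-{[tert-butyl(dimethyl)silyl]oxy}ethenyl]oxy}but-1-en-1-yl 2-(diethoxyphosphoryl)acetate
Product: 10 (5S,6S)-5-{[tert-butyl(dimethyl)silyl]oxy}-6-[(E)-prop-1-en-1-yl]-5,6-dihydro-2H-pyran-2-one, via Claisen aldehyde 9 (not isolated)
Conditions: PhMe, 110 °C; then, in the same flask, LiCl, iPr2NEt, MeCN, 0 °C → rt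
Reagents that add atoms: none
Why: Proposed new method: heating 8 should set off a Claisen ([3,3]-sigmatropic) rearrangement of the allyl vinyl ether array C5=C4–O–C8–C7=C6, which forms C5–C6, converts C4 into the aldehyde of 9 and C7=C8 into the propenyl alkene; LiCl/iPr2NEt then deprotonates the phosphonoacetate on O1 at C3, and the lithium-chelated carbanion adds to the C4 aldehyde and eliminates diethyl phosphate (intramolecular Horner–Wadsworth–Emmons olefination, C3=C4), so that the oxygen that tethered the two halves leaves the molecule. The closest known reaction types are the aliphatic Claisen rearrangement of allyl vinyl ethers that carry oxygen donors (6-alkoxy allyl vinyl ethers, and the enolates of α-allyloxy ketones in the anionic oxy-Claisen variant) and the Masamune–Roush intramolecular HWE closure of β-(phosphonoacetoxy) aldehydes to 5,6-dihydropyran-2-ones; new are the 1-siloxy/6-acyloxy pattern and the coupling of both events in one flask. The only ring formed, the six-membered lactone, closes in the 6-exo-trig mode (C3 carbanion onto the exocyclic C4=O), and the ring size enforces the Z geometry of C3=C4. C6 is controlled by the carbinol centre C8 through a chair transition state with the C8 methyl group equatorial (bond making at C6 on the face from which the C8–O bond leaves), which gives (6S) and the E-propenyl group; C5 is controlled relative to C6 by the two alkene geometries, the (Z)-silyl enol ether and the (Z)-enol ester giving the syn (5S,6S) pair in the chair, which is the cis-lactone. The step needs chair over boat selectivity and an equatorial C8 methyl group, both secured by the acyclic substrate in which an axial methyl group would be 1,3-diaxial to the axial acyloxy group on C6; it also needs ring closure to outrun β-elimination of the C6 acyloxy group and epimerization at C5 of aldehyde 9, which the neutral thermal first stage and the weak amine/lithium salt base acting on a six-ring intramolecular olefination at 0 °C should secure.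

Step 7
Reactants: 10 (5S,6S)-5-{[tert-butyl(dimethyl)silyl]oxy}-6-[(E)-prop-1-en-1-yl]-5,6-dihydro-2H-pyran-2-one
Product: 11 (5S,6S)-5-hydroxy-6-[(E)-prop-1-en-1-yl]-5,6-dihydro-2H-pyran-2-one (phomalactone)
Conditions: HF·pyridine, THF, 0 °C → rt
Reagents that add atoms: none
Why: Fluoride-mediated desilylation of the secondary silyl ether without base, so that neither C5 epimerization nor base-triggered translactonization to the butenolide is opened.

Step 8
Reactants: 12 (S)-4-benzyloxazolidin-2-one; 13 octanoyl chloride
Product: 14 (S)-4-benzyl-3-octanoyloxazolidin-2-one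
Conditions: n-BuLi, THF, −78 °C; then 13, −78 → 0 °C
Reagents that add atoms: none
Why: N-Acylation of the lithiated Evans oxazolidinone by the acid chloride (acyl substitution at nitrogen); the auxiliary centre is not touched.

Step 9
Reactants: 14 (S)-4-benzyl-3-octanoyloxazolidin-2-one
Product: 15 (S)-4-benzyl-3-[(S)-2-methyloctanoyl]oxazolidin-2-one
Conditions: NaN(SiMe3)2, THF, −78 °C; then MeI
Reagents that add atoms: iodomethane (MeI), CI
Why: Evans asymmetric alkylation: NaN(SiMe3)2 gives the chelated Z-enolate, which should take up iodomethane on the face opposite to the benzyl group and so set the (S)-configured methyl-bearing centre.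

Step 10
Reactants: 15 (S)-4-benzyl-3-[(S)-2-methyloctanoyl]oxazolidin-2-one
Product: 16 (S)-2-methyloctan-1-ol
Conditions: LiBH4, H2O (1 equiv), Et2O, 0 °C
Reagents that add atoms: none
Why: Reductive removal of the auxiliary (LiBH4 reduction of the imide acyl group) gives the primary alcohol without touching the α-centre and returns the oxazolidinone.

Step 11
Reactants: 16 (S)-2-methyloctan-1-ol
Product: 17 (S)-2-methyloctanal
Conditions: Dess–Martin periodinane, CH2Cl2, 0 °C → rt
Reagents that add atoms: none
Why: Dess–Martin oxidation, a non-basic oxidation that should not epimerize the α-branched aldehyde, which is used at once.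

Step 12
Reactants: 17 (S)-2-methyloctanal; 18 2-(triphenylphosphoranylidene)propanal
Product: 19 (2E,4S)-2,4-dimethyldec-2-enal
Conditions: PhMe, 90 °C
Reagents that add atoms: none
Why: Wittig olefination with a stabilized α-methyl formyl ylide, which should give the trisubstituted (E)-enal and is only weakly basic toward the α-centre.

Step 13
Reactants: 19 (2E,4S)-2,4-dimethyldec-2-enal; 20 triethyl phosphonoacetate
Product: 21 ethyl (2E,4E,6S)-4,6-dimethyldodeca-2,4-dienoate
Conditions: NaH, THF, 0 °C → rt
Reagents that add atoms: none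
Why: Horner–Wadsworth–Emmons olefination of the enal with the sodium phosphonate, E-selective for the new disubstituted alkene.

Step 14
Reactants: 21 ethyl (2E,4E,6S)-4,6-dimethyldodeca-2,4-dienoate
Product: 22 (2E,4E,6S)-4,6-dimethyldodeca-2,4-dienoic acid
Conditions: LiOH, THF/MeOH/H2O, rt; then aq. HCl
Reagents that add atoms: lithium hydroxide, [Li+].[OH-]
Why: Saponification of the ethyl ester; the stereocentre lies beyond the trisubstituted alkene and is not acidified.

Step 15
Reactants: 11 (5S,6S)-5-hydroxy-6-[(E)-prop-1-en-1-yl]-5,6-dihydro-2H-pyran-2-one; 22 (2E,4E,6S)-4,6-dimethyldodeca-2,4-dienoic acid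
Product: 23 (5S,6S)-2-oxo-6-[(E)-prop-1-en-1-yl]-5,6-dihydro-2H-pyran-5-yl (2E,4E,6S)-4,6-dimethyldodeca-2,4-dienoate (CNP0240957.1)
Conditions: DCC, DMAP (cat.), CH2Cl2, 0 °C → rt
Reagents that add atoms: none
Why: Steglich esterification (carbodiimide activation, acyl transfer through the acylpyridinium) of the secondary C5 hydroxyl group with retention at C5, mild enough for the unsaturated lactone.

Compound list
1 | (S)-but-3-yn-2-ol | C[C@H](O)C#C | starting material
2 | (2-bromoethoxy)(tert-butyl)dimethylsilane | CC(C)(C)[Si](C)(C)OCCBr | starting material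
3 | (S)-tert-butyl[2-(but-3-yn-2-yloxy)ethoxy]dimethylsilane | C[C@H](OCCO[Si](C)(C)C(C)(C)C)C#C | intermediate
4 | 2-(diethoxyphosphoryl)acetic acid | CCOP(=O)(OCC)CC(=O)O | starting material
5 | (1Z,3S)-3-(2-{[tert-butyl(dimethyl)silyl]oxy}ethoxy)but-1-en-1-yl 2-(diethoxyphosphoryl)acetate | C[C@H](OCCO[Si](C)(C)C(C)(C)C)/C=C\OC(=O)CP(=O)(OCC)OCC | intermediate
6 | (1Z,3S)-3-(2-hydroxyethoxy)but-1-en-1-yl 2-(diethoxyphosphoryl)acetate | C[C@H](OCCO)/C=C\OC(=O)CP(=O)(OCC)OCC | intermediate
7 | (1Z,3S)-3-(2-oxoethoxy)but-1-en-1-yl 2-(diethoxyphosphoryl)acetate | C[C@H](OCC=O)/C=C\OC(=O)CP(=O)(OCC)OCC | intermediate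
8 | (1Z,3S)-3-{[(Z)-2-{[tert-butyl(dimethyl)silyl]oxy}ethenyl]oxy}but-1-en-1-yl 2-(diethoxyphosphoryl)acetate | C[C@H](O/C=C\O[Si](C)(C)C(C)(C)C)/C=C\OC(=O)CP(=O)(OCC)OCC | intermediate
9 | (2R,3S,4E)-2-{[tert-butyl(dimethyl)silyl]oxy}-1-oxohex-4-en-3-yl 2-(diethoxyphosphoryl)acetate | C/C=C/[C@H](OC(=O)CP(=O)(OCC)OCC)[C@H](C=O)O[Si](C)(C)C(C)(C)C | intermediate
10 | (5S,6S)-5-{[tert-butyl(dimethyl)silyl]oxy}-6-[(E)-prop-1-en-1-yl]-5,6-dihydro-2H-pyran-2-one | C/C=C/[C@@H]1OC(=O)C=C[C@@H]1O[Si](C)(C)C(C)(C)C | intermediate
11 | (5S,6S)-5-hydroxy-6-[(E)-prop-1-en-1-yl]-5,6-dihydro-2H-pyran-2-one (phomalactone) | C/C=C/[C@@H]1OC(=O)C=C[C@@H]1O | intermediate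
12 | (S)-4-benzyloxazolidin-2-one | O=C1N[C@@H](Cc2ccccc2)CO1 | starting material
13 | octanoyl chloride | CCCCCCCC(=O)Cl | starting material
14 | (S)-4-benzyl-3-octanoyloxazolidin-2-one | CCCCCCCC(=O)N1[C@@H](Cc2ccccc2)COC1=O | intermediate
15 | (S)-4-benzyl-3-[(S)-2-methyloctanoyl]oxazolidin-2-one | CCCCCC[C@H](C)C(=O)N1[C@@H](Cc2ccccc2)COC1=O | intermediate
16 | (S)-2-methyloctan-1-ol | CCCCCC[C@H](C)CO | intermediate
17 | (S)-2-methyloctanal | CCCCCC[C@H](C)C=O | intermediate
18 | 2-(triphenylphosphoranylidene)propanal | CC(C=O)=P(c1ccccc1)(c1ccccc1)c1ccccc1 | starting material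
19 | (2E,4S)-2,4-dimethyldec-2-enal | CCCCCC[C@H](C)/C=C(\C)C=O | intermediate
20 | triethyl phosphonoacetate | CCOC(=O)CP(=O)(OCC)OCC | starting material
21 | ethyl (2E,4E,6S)-4,6-dimethyldodeca-2,4-dienoate | CCCCCC[C@H](C)/C=C(C)/C=C/C(=O)OCC | intermediate
22 | (2E,4E,6S)-4,6-dimethyldodeca-2,4-dienoic acid | CCCCCC[C@H](C)/C=C(C)/C=C/C(=O)O | intermediate
23 | (5S,6S)-2-oxo-6-[(E)-prop-1-en-1-yl]-5,6-dihydro-2H-pyran-5-yl (2E,4E,6S)-4,6-dimethyldodeca-2,4-dienoate | C/C=C/[C@@H]1OC(=O)C=C[C@@H]1OC(=O)/C=C/C(C)=C/[C@@H](C)CCCCCC | target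

Total step count: 15. Longest linear sequence: 8 steps (steps 1–7 and 15; the acid branch, steps 8–14 and 15, is equally long).

Steps most likely to fail

Step 6 (proposed new method). What may go wrong: the doubly Z-substituted [3,3] shift may be slow compared with thermal breakdown of the enol ester, it may leak through a boat transition state (loss of the syn relationship), or aldehyde 9 may suffer β-elimination or C5 epimerization before the ring closes. Fallback with known chemistry and a different bond order (C5–C6 by allylboration, O1–C2 by acylation, C3=C4 by metathesis): it cannot branch from an intermediate of the route, because every compound from 3 to 8 already carries the tether. It therefore sets out from commercial (E)-but-2-enal and allyl methoxymethyl ether in place of compound 1, and comes back to the route at compound 11. Allyl methoxymethyl ether is metalated (s-BuLi, THF, −78 °C) and transferred to boron with (+)-Ipc2BOMe and BF3·OEt2; the (Z)-γ-(methoxymethoxy)allylborane adds to (E)-but-2-enal (Brown alkoxyallylboration, then NaOH/H2O2) and should give (3S,4S,5E)-3-(methoxymethoxy)hepta-1,5-dien-4-ol F1. Acryloyl chloride, Et3N and DMAP give (3S,4S,5E)-3-(methoxymethoxy)hepta-1,5-dien-4-yl prop-2-enoate F2. Ring-closing metathesis with the second-generation Grubbs catalyst (CH2Cl2, 40 °C), which starts at the terminal vinyl group, gives (5S,6S)-5-(methoxymethoxy)-6-[(E)-prop-1-en-1-yl]-5,6-dihydro-2H-pyran-2-one F3. Removal of the methoxymethyl group (Me2BBr, CH2Cl2, −78 °C) gives 11.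

Step 5. What may go wrong: enolization under silyl triflate/amine conditions may give an E/Z mixture (the E-enol silane is carried by the chair into the trans-lactone), and the acidic phosphonoacetate may be silylated or may condense with the activated aldehyde. Fallback that changes the reactive intermediate from a neutral enol silane to a chelated metal enediolate: it sets out from 7 and comes back at 11, bypassing 8–10. Adding 7 to KN(SiMe3)2 (2.2 equiv, THF, −78 °C) should give the dianion (phosphonate carbanion plus potassium enediolate), whose five-membered chelate can only be Z. The charge-accelerated shift (anionic oxy-Claisen) on warming to −20 °C would give the potassium alkoxide of (2R,3S,4E)-2-hydroxy-1-oxohex-4-en-3-yl 2-(diethoxyphosphoryl)acetate F4, which closes at once by the intramolecular HWE reaction; a quench with AcOH at −78 °C gives 11.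

Step 2. What may go wrong: Markovnikov addition, ionization of the propargylic C–O bond at the ruthenium vinylidene stage, or erosion of the Z geometry. Fallback that replaces alkyne hydro-oxycarbonylation by a C–O cross-coupling: it sets out from 3 and comes back at 5. Compound 3 is iodinated at the alkyne terminus (N-iodosuccinimide, AgNO3 cat., acetone) to (S)-tert-butyl{2-[(4-iodobut-3-yn-2-yl)oxy]ethoxy}dimethylsilane F5. Diimide reduction (2-nitrobenzenesulfonohydrazide, Et3N) gives (S,Z)-tert-butyl{2-[(4-iodobut-3-en-2-yl)oxy]ethoxy}dimethylsilane F6. Copper-catalysed coupling of F6 with acid 4 (CuI, N,N'-dimethylethylenediamine, Cs2CO3, PhMe, 80 °C), which keeps the alkene geometry, gives 5.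

Further compounds
F1 | step 6 | (3S,4S,5E)-3-(methoxymethoxy)hepta-1,5-dien-4-ol | C/C=C/[C@H](O)[C@@H](OCOC)C=C
F2 | step 6 | (3S,4S,5E)-3-(methoxymethoxy)hepta-1,5-dien-4-yl prop-2-enoate | C/C=C/[C@H](OC(=O)C=C)[C@@H](OCOC)C=C
F3 | step 6 | (5S,6S)-5-(methoxymethoxy)-6-[(E)-prop-1-en-1-yl]-5,6-dihydro-2H-pyran-2-one | C/C=C/[C@@H]1OC(=O)C=C[C@@H]1OCOC
F4 | step 5 | (2R,3S,4E)-2-hydroxy-1-oxohex-4-en-3-yl 2-(diethoxyphosphoryl)acetate | C/C=C/[C@H](OC(=O)CP(=O)(OCC)OCC)[C@H](C=O)O
F5 | step 2 | (S)-tert-butyl{2-[(4-iodobut-3-yn-2-yl)oxy]ethoxy}dimethylsilane | C[C@H](OCCO[Si](C)(C)C(C)(C)C)C#CI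
F6 | step 2 | (S,Z)-tert-butyl{2-[(4-iodobut-3-en-2-yl)oxy]ethoxy}dimethylsilane | C[C@H](OCCO[Si](C)(C)C(C)(C)C)/C=C\I
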